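## Analysis of the target

The target 22 is a 2,3-dihydrobenzofuran. A benzo ring (C3a to C7a) is fused to a dihydrofuran ring (O1, C2, C3); C2 carries a 4-hydroxy-3,5-dimethoxyphenyl (syringyl) ring, C3 a hydroxymethyl group, C7 a methoxy group and C5 an (E)-propenoic acid. The two stereocentres are adjacent, C2 (S) and C3 (R), with the aryl group and the CH2OH group trans on the five-membered ring. C2 is benzylic to the free-phenol ring and bears the ring oxygen, so it can open to a para-quinone methide and reclose; its configuration is therefore under thermodynamic control and settles trans to C3. C3 is an all-carbon benzylic centre that cannot be corrected later, so it is the centre that must be made in absolute sense. Sensitive groups are the electron-rich free phenol (oxidants), the benzylic aryl ether (strong acid or hot base), the cinnamic acid (reduction) and the primary alcohol. The difficulty is to attach two different, highly oxygenated arenes to neighbouring sp3 carbons with control at C3, without an oxidant touching the syringyl ring, and to bring in the C5 side chain at the right oxidation level. The strategy rests on one feature: C2 and C3 each carry exactly one aryl carbon (C2 the syringyl carbon, C3 the benzo carbon C3a) and C2 also carries oxygen, so the C2–C3 unit is an alkene across which two aryl groups are added while boron on C2 holds the place of that oxygen.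

## Retrosynthetic reasoning

The side-chain C=C bond of 22 is cut first, giving aldehyde 19 and malonic acid 20. The alkene and the acid are the groups least tolerant of earlier chemistry, and a condensation with decarboxylation needs no protection of the phenol or the alcohol. The forward reaction has to give the (E)-acid without opening the dihydrofuran ring.

The O1–C2 bond of 19 is cut next, giving the open alcohol 16, in which both phenols, the primary alcohol and the aldehyde are masked by acid-labile groups. This bond is chosen because C2 lies beside the syringyl ring and ionises readily. One acid treatment should strip every protecting group, ionise C2 and let the ortho phenol close the ring. Ring closure is reversible, so C2 is set trans to C3 whatever its configuration in 16. The C5 carbon is carried as an acetal and not as an ester, because an ester would need a hydride reduction and a reoxidation after the syringyl phenol is free.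

The C2–O bond of 16 is traced to the C2–B bond of boronic ester 15. Oxidation of a C–B bond goes with retention and needs only alkaline peroxide, which none of the masked groups in 15 should notice.

In 15 the two aryl–carbon bonds C2–syringyl and C3–C3a are cut together. This is the central disconnection: it leads back to three simple pieces, the aryllithium 13 (from bromide 2), the (E)-alkenylboronic ester 8 and the aryl triflate 12, and both bonds and both stereocentres form in one catalytic step. The forward reaction is a 1,2-shift of the syringyl group from boron to C2, triggered by an arylpalladium species that then delivers the benzo carbon to C3. A chiral ferrocenyl bisphosphine on palladium chooses the alkene face. Because the alkene carries a substituent on its β-carbon, boron must bear the hindered diol 4; a smaller diol would let palladium take a group directly from boron. The silyl ether on the three-carbon piece only has to last until the acid step.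

Triflate 12 is taken back through aldehyde 11 and phenol 10 to the dihydroxy aldehyde 9. The two hydroxyls of 9 differ in acidity, the one para to the formyl group being the stronger acid, so it can be etherified first and the other one turned into the triflate. The acetal is put on last, under conditions too mild to cleave the aryl acetal ether.

Boronic ester 8 is cut at boron into alkyne 6 and diol 4. Syn hydroboration of the terminal alkyne fixes the (E) geometry, and the diol then displaces the first ligand on boron. Alkyne 6 comes from the alcohol 5 by silylation, and diol 4 from the dione 3 by double methyl addition.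

Aryllithium 13 comes from bromide 2 by halogen–lithium exchange, and 2 from the phenol 1 by etherification. The exchange is planned so that no lithium halide is left, since halide would occupy the site on palladium that the alkene needs.

## Alternatives that were turned down

Alternative 1: The disconnection is the C3–C3a bond, with the hydroxymethyl carbon traced back to the carbonyl carbon of a six-membered ketone, (2S)-6-bromo-8-methoxy-2-[3,5-dimethoxy-4-(pivaloyloxy)phenyl]chroman-4-one A1. In the forward key step an iodine-based two-electron oxidant with strong acid in an orthoester converts A1 into its ketal and places the iodine group on the α-carbon. The benzo carbon then shifts from the ketal carbon to that carbon, so the ring contracts and the old carbonyl carbon leaves the ring as an ester. The product is methyl (2S,3S)-5-bromo-2-[3,5-dimethoxy-4-(pivaloyloxy)phenyl]-7-methoxy-2,3-dihydro-1-benzofuran-3-carboxylate A2.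
- For it: only one stereocentre has to be made by asymmetric synthesis, and the trans relationship follows from the rearrangement itself.
- Against it: the 2-aryl group of A1 is very electron-rich even as its pivalate, so its own 1,2-shift and simple dehydrogenation compete with the ring contraction. The stereocentre of A1 sits beside an aryl ether that can open by a retro-oxa-Michael reaction in acid. C3 of A2 is acidic and can open the ring by β-elimination. After the key step an ester reduction, a Heck reaction on the bromide and two deprotections remain.
- Comparison: this alternative is stronger on the trans relationship, which it delivers directly and not by later equilibration, and it needs no organolithium chemistry. The chosen strategy offers both aryl–carbon bonds in one step from three simple pieces, no oxidant near the electron-rich rings, and stereochemical information stored at C3, which cannot epimerise.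

Alternative 2: The disconnection cuts C2–C3 and O1–C2. C2 with its aryl group comes from a benzylic sulfonium ylide that carries a chiral sulfide, and the rest of the ring from an ortho-quinone methide, 4-bromo-6-[2-(tert-butyldimethylsilyloxy)ethylidene]-2-methoxycyclohexa-2,4-dien-1-one A3, generated with base from a sulfone. In the forward key step the ylide carbon adds to the methide carbon and the phenoxide displaces the sulfide. The product is 4-[(2S,3R)-5-bromo-3-(tert-butyldimethylsilyloxymethyl)-7-methoxy-2,3-dihydro-1-benzofuran-2-yl]-2,6-dimethoxyphenyl pivalate A4.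
- For it: the ring and both stereocentres form in one step, and the trans product follows from the anti displacement in the betaine.
- Against it: A3 has a silyloxy group β to the methide carbon and can tautomerise or eliminate before the ylide arrives. The chirality is stoichiometric. The addition of a stabilised benzylic ylide is reversible, so control at C3 by a remote sulfur centre is uncertain. A sulfonium salt on so electron-rich a benzylic carbon can lose its sulfide. A Heck reaction and deprotections still follow.
- Comparison: this alternative is as strong or stronger in step count and closes the ring directly. The chosen strategy offers catalytic, ligand-controlled face selection on a stable alkene in place of a transient quinone methide, and control at C3 that does not depend on a reversible addition.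

Alternative 3: The disconnection is O1–C2 alone, from methyl (2E)-3-{3-[(2R)-1-(tert-butyldimethylsilyloxy)-3-(4-hydroxy-3,5-dimethoxyphenyl)propan-2-yl]-4-hydroxy-5-methoxyphenyl}prop-2-enoate A5, which has a CH2 group at C2. In the forward key step a silver-based oxidant or a high-potential quinone oxidises the syringyl phenol to its para-quinone methide, and the ortho phenol of the other ring adds to the methide carbon. The product is methyl (2E)-3-[(2S,3R)-3-(tert-butyldimethylsilyloxymethyl)-2-(4-hydroxy-3,5-dimethoxyphenyl)-7-methoxy-2,3-dihydro-1-benzofuran-5-yl]prop-2-enoate A6.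
- For it: the closure is biomimetic, the acrylate is already in place and C2 needs no oxygen beforehand.
- Against it: A5 contains a second oxidisable phenol, a 4-hydroxycinnamate, whose radical couples intermolecularly under the same oxidants. The quinone methide can tautomerise to a stilbene and so destroy C3. The single stereocentre of A5 needs its own multi-step asymmetric synthesis, which builds one carbon–carbon bond at a time.
- Comparison: on the ring closure the two strategies are equal, since both pass through the same kind of quinone methide and both rely on the trans preference; the alternative is stronger in needing no oxygen at C2. The chosen strategy gets that oxygen from the boron that the coupling leaves behind and reaches the quinone methide by acid ionisation, so no oxidant has to tell two phenols apart.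

Key step: step 8

Assumption: the (Rp,Rp) antipode of the ferrocenyl bisphosphine named in step 8 is taken to place the aryl group on the si face of C3; if a model coupling shows the opposite sense, its mirror image is used and nothing else changes.

## Route

Step 1
Reactants: 1 4-bromo-2,6-dimethoxyphenol
Product: 2 5-bromo-1,3-dimethoxy-2-(methoxymethoxy)benzene
Conditions: NaH, MOMCl, THF/DMF, 0 °C to rt
Reagents that add atoms: chloromethyl methyl ether, COCCl
Why: Williamson etherification of the sodium phenoxide; the acetal ether tolerates the organolithium of step 8 and falls in the acid of step 10.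

Step 2
Reactants: 3 acenaphthylene-1,2-dione
Product: 4 cis-1,2-dimethyl-1,2-dihydroacenaphthylene-1,2-diol (meso)
Conditions: AlMe3 (2.5 equiv), toluene, 0 °C to rt; HCl (1 M aq.); recrystallisation
Reagents that add atoms: trimethylaluminium, C[Al](C)C
Why: Two successive 1,2-additions of methyl to the 1,2-dione; the second methyl should enter anti to the bulky aluminium alkoxide and so give mainly the cis diol. Only the cis diol can bridge boron, so any trans isomer is removed on recrystallisation or stays behind in step 4.

Step 3
Reactants: 5 prop-2-yn-1-ol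
Product: 6 tert-butyldimethyl(prop-2-yn-1-yloxy)silane
Conditions: TBSCl, imidazole, CH2Cl2, 0 °C to rt
Reagents that add atoms: tert-butyldimethylsilyl chloride, CC(C)(C)[Si](C)(C)Cl
Why: Standard silylation of a primary alcohol; the silyl ether blocks the hydroxyl during hydroboration and the coupling and is meant to fall in step 10.

Step 4
Reactants: 6 tert-butyldimethyl(prop-2-yn-1-yloxy)silane; 4 cis-1,2-dimethyl-1,2-dihydroacenaphthylene-1,2-diol
Product: 8 cis-1,2-dimethylacenaphthene-1,2-diol (mac) ester of (E)-3-(tert-butyldimethylsilyloxy)prop-1-enylboronic acid, via alkenyl catecholboronate 7 (not isolated)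
Conditions: catecholborane, neat, 70 °C; then 4, THF, rt
Reagents that add atoms: catecholborane, B1Oc2ccccc2O1
Why: Syn hydroboration of the terminal alkyne puts boron on the terminal carbon and fixes the (E) geometry. The aliphatic cis diol then displaces catechol from boron, as in the usual one-pot route to alkenyl boronic esters of tertiary diols.

Step 5
Reactants: 9 3,4-dihydroxy-5-methoxybenzaldehyde
Product: 10 3-hydroxy-5-methoxy-4-(methoxymethoxy)benzaldehyde
Conditions: K2CO3 (1.0 equiv), MOMCl (1.0 equiv), acetone, 0 °C to rt
Reagents that add atoms: chloromethyl methyl ether, COCCl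
Why: Regioselective Williamson etherification: the hydroxyl para to the formyl group is the stronger acid, so one equivalent of carbonate should form that phenoxide and only it is alkylated. The same preference is known for methylation and benzylation of this aldehyde.

Step 6
Reactants: 10 3-hydroxy-5-methoxy-4-(methoxymethoxy)benzaldehyde
Product: 11 5-formyl-3-methoxy-2-(methoxymethoxy)phenyl trifluoromethanesulfonate
Conditions: PhNTf2, Et3N, DMAP (cat.), CH2Cl2, rt
Reagents that add atoms: N-phenylbis(trifluoromethanesulfonimide), O=S(=O)(N(c1ccccc1)S(=O)(=O)C(F)(F)F)C(F)(F)F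
Why: Sulfonylation of the remaining phenol with a mild triflyl donor that leaves the aldehyde and the acetal ether alone.

Step 7
Reactants: 11 5-formyl-3-methoxy-2-(methoxymethoxy)phenyl trifluoromethanesulfonate
Product: 12 5-(dimethoxymethyl)-3-methoxy-2-(methoxymethoxy)phenyl trifluoromethanesulfonate
Conditions: HC(OMe)3, MeOH, PPTS (cat.), rt; Et3N quench
Reagents that add atoms: trimethyl orthoformate, COC(OC)OC; methanol, CO
Why: Acetalisation of an aryl aldehyde driven by the orthoester as water scavenger. A pyridinium salt at room temperature is too weak an acid to cleave the aryl methoxymethyl ether, and the acetal keeps the aldehyde away from the boron ate complex.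

Step 8
Reactants: 2 5-bromo-1,3-dimethoxy-2-(methoxymethoxy)benzene; 8 mac ester of (E)-3-(tert-butyldimethylsilyloxy)prop-1-enylboronic acid; 12 5-(dimethoxymethyl)-3-methoxy-2-(methoxymethoxy)phenyl trifluoromethanesulfonate
Product: 15 mac ester of (1S,2R)-3-(tert-butyldimethylsilyloxy)-2-[5-(dimethoxymethyl)-3-methoxy-2-(methoxymethoxy)phenyl]-1-[3,5-dimethoxy-4-(methoxymethoxy)phenyl]propylboronic acid, via aryllithium 13 (not isolated), via lithium boronate complex 14 (not isolated)
Conditions: 2, n-BuLi (1.0 equiv to 2), THF, −78 °C; 8, −78 °C to rt; concentrate in vacuo; then Pd(OAc)2 (3 mol%), (αS,αS)-2,2'-bis(α-N,N-dimethylaminophenylmethyl)-(R,R)-1,1'-bis[bis(4-methoxy-3,5-dimethylphenyl)phosphino]ferrocene (a MandyPhos ligand, 3.6 mol%), 12 (1.1 equiv), THF, 60 °C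
Reagents that add atoms: none
Why: The closest known reaction type is the palladium-catalysed enantioselective conjunctive cross-coupling of β-substituted alkenylboron ate complexes of the mac diol with aryl triflates, in which an aryllithium supplies the migrating group. Zerovalent palladium, formed from Pd(OAc)2 and the bisphosphine, adds to the C–OTf bond of 12, and the cationic arylpalladium binds the alkene of 14. This binding triggers a 1,2-shift of the syringyl group from boron to C2 on the face opposite palladium, and reductive elimination with retention then forms the C3–C3a bond; no ring is closed. The chiral bisphosphine decides which alkene face palladium occupies and so sets C3, with the aryl group on the si face. The anti relationship of migration and palladation on an (E)-alkene sets C2 relative to C3, giving the (1S,2R) boronic ester. The step needs the metallate shift to win over direct transfer of a group from boron to palladium; the bulky mac diol shields the boron–oxygen atoms and is what secures this for a β-substituted alkene. Exchange with n-BuLi leaves 1-bromobutane, which is removed on concentration, so no halide competes with the alkene for the cationic palladium. The aryllithium is consumed by 8 before 12 is added, so the triflate, the acetal and the acetal ethers never meet an organolithium.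

Step 9
Reactants: 15 mac ester of (1S,2R)-3-(tert-butyldimethylsilyloxy)-2-[5-(dimethoxymethyl)-3-methoxy-2-(methoxymethoxy)phenyl]-1-[3,5-dimethoxy-4-(methoxymethoxy)phenyl]propylboronic acid
Product: 16 (1S,2R)-3-(tert-butyldimethylsilyloxy)-2-[5-(dimethoxymethyl)-3-methoxy-2-(methoxymethoxy)phenyl]-1-[3,5-dimethoxy-4-(methoxymethoxy)phenyl]propan-1-ol
Conditions: H2O2 (30% aq.), NaOH (3 M aq.), THF, 0 °C to rt
Reagents that add atoms: hydrogen peroxide, OO
Why: Boronate oxidation: hydroperoxide adds to boron and the benzylic carbon shifts from boron to oxygen with retention. The substrate has no ester, and the acetal, the acetal ethers and the silyl ether are inert to cold alkaline peroxide; diol 4 is recovered.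

Step 10
Reactants: 16 (1S,2R)-3-(tert-butyldimethylsilyloxy)-2-[5-(dimethoxymethyl)-3-methoxy-2-(methoxymethoxy)phenyl]-1-[3,5-dimethoxy-4-(methoxymethoxy)phenyl]propan-1-ol
Product: 19 (2S,3R)-2-(4-hydroxy-3,5-dimethoxyphenyl)-3-(hydroxymethyl)-7-methoxy-2,3-dihydro-1-benzofuran-5-carbaldehyde, via deprotected diol 17 (not isolated), via para-quinone methide 18 (not isolated)
Conditions: HCl (3 M aq.), THF, 45 °C
Reagents that add atoms: water, O
Why: Acid hydrolysis should remove both methoxymethyl ethers, the silyl ether and the dimethyl acetal. The freed 4-hydroxybenzylic alcohol then ionises to the protonated para-quinone methide, and the ortho phenol closes the ring on the methide carbon in a 5-exo-trig addition. Ionisation and closure are reversible, so C2 should settle trans to the untouched C3, as is known for acid cyclisation of 1,2-diarylpropane-1,3-diols to trans-2-aryl-2,3-dihydrobenzofurans.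

Step 11
Reactants: 19 (2S,3R)-2-(4-hydroxy-3,5-dimethoxyphenyl)-3-(hydroxymethyl)-7-methoxy-2,3-dihydro-1-benzofuran-5-carbaldehyde; 20 malonic acid
Product: 22 (2E)-3-[(2S,3R)-2-(4-hydroxy-3,5-dimethoxyphenyl)-3-(hydroxymethyl)-7-methoxy-2,3-dihydro-1-benzofuran-5-yl]prop-2-enoic acid, via arylidenemalonic acid 21 (not isolated)
Conditions: pyridine, piperidine (cat.), 80 °C
Reagents that add atoms: none
Why: Knoevenagel condensation followed by decarboxylation (Doebner modification) should give the (E)-cinnamic acid. The aldehyde sits on the ring whose oxygen is etherified, so no phenoxide deactivates it, and the free phenol and primary alcohol need no protection.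

## Compound list

1 | 4-bromo-2,6-dimethoxyphenol | COc1cc(Br)cc(OC)c1O | starting material
2 | 5-bromo-1,3-dimethoxy-2-(methoxymethoxy)benzene | COCOc1c(OC)cc(Br)cc1OC | intermediate
3 | acenaphthylene-1,2-dione | O=C1C(=O)c2cccc3cccc1c23 | starting material
4 | cis-1,2-dimethyl-1,2-dihydroacenaphthylene-1,2-diol (meso) | O[C@]1(C)c2cccc3cccc(c23)[C@]1(C)O | intermediate
5 | prop-2-yn-1-ol | C#CCO | starting material
6 | tert-butyldimethyl(prop-2-yn-1-yloxy)silane | C#CCO[Si](C)(C)C(C)(C)C | intermediate
7 | 2-[(E)-3-(tert-butyldimethylsilyloxy)prop-1-enyl]-1,3,2-benzodioxaborole | CC(C)(C)[Si](C)(C)OC/C=C/B1Oc2ccccc2O1 | intermediate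
8 | cis-1,2-dimethylacenaphthene-1,2-diol (mac) ester of (E)-3-(tert-butyldimethylsilyloxy)prop-1-enylboronic acid | CC(C)(C)[Si](C)(C)OC/C=C/B1O[C@]2(C)c3cccc4cccc(c34)[C@]2(C)O1 | intermediate
9 | 3,4-dihydroxy-5-methoxybenzaldehyde | COc1cc(C=O)cc(O)c1O | starting material
10 | 3-hydroxy-5-methoxy-4-(methoxymethoxy)benzaldehyde | COCOc1c(O)cc(C=O)cc1OC | intermediate
11 | 5-formyl-3-methoxy-2-(methoxymethoxy)phenyl trifluoromethanesulfonate | COCOc1c(OC)cc(C=O)cc1OS(=O)(=O)C(F)(F)F | intermediate
12 | 5-(dimethoxymethyl)-3-methoxy-2-(methoxymethoxy)phenyl trifluoromethanesulfonate | COCOc1c(OC)cc(C(OC)OC)cc1OS(=O)(=O)C(F)(F)F | intermediate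
13 | [3,5-dimethoxy-4-(methoxymethoxy)phenyl]lithium | [Li]c1cc(OC)c(OCOC)c(OC)c1 | intermediate
14 | lithium [(E)-3-(tert-butyldimethylsilyloxy)prop-1-enyl][3,5-dimethoxy-4-(methoxymethoxy)phenyl]borate of diol 4 (boron ate complex) | [Li+].COCOc1c(OC)cc(cc1OC)[B-]1(/C=C/CO[Si](C)(C)C(C)(C)C)O[C@]2(C)c3cccc4cccc(c34)[C@]2(C)O1 | intermediate
15 | mac ester of (1S,2R)-3-(tert-butyldimethylsilyloxy)-2-[5-(dimethoxymethyl)-3-methoxy-2-(methoxymethoxy)phenyl]-1-[3,5-dimethoxy-4-(methoxymethoxy)phenyl]propylboronic acid | COCOc1c(OC)cc(C(OC)OC)cc1[C@H](CO[Si](C)(C)C(C)(C)C)[C@H](B1O[C@]2(C)c3cccc4cccc(c34)[C@]2(C)O1)c1cc(OC)c(OCOC)c(OC)c1 | intermediate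
16 | (1S,2R)-3-(tert-butyldimethylsilyloxy)-2-[5-(dimethoxymethyl)-3-methoxy-2-(methoxymethoxy)phenyl]-1-[3,5-dimethoxy-4-(methoxymethoxy)phenyl]propan-1-ol | COCOc1c(OC)cc(C(OC)OC)cc1[C@H](CO[Si](C)(C)C(C)(C)C)[C@H](O)c1cc(OC)c(OCOC)c(OC)c1 | intermediate
17 | 3-[(1S,2R)-1,3-dihydroxy-1-(4-hydroxy-3,5-dimethoxyphenyl)propan-2-yl]-4-hydroxy-5-methoxybenzaldehyde | O=Cc1cc(OC)c(O)c(c1)[C@H](CO)[C@H](O)c1cc(OC)c(O)c(OC)c1 | intermediate
18 | 3-[(2R)-1-(3,5-dimethoxy-4-oxocyclohexa-2,5-dien-1-ylidene)-3-hydroxypropan-2-yl]-4-hydroxy-5-methoxybenzaldehyde | O=Cc1cc(OC)c(O)c(c1)[C@H](CO)C=C1C=C(OC)C(=O)C(OC)=C1 | intermediate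
19 | (2S,3R)-2-(4-hydroxy-3,5-dimethoxyphenyl)-3-(hydroxymethyl)-7-methoxy-2,3-dihydro-1-benzofuran-5-carbaldehyde | COc1cc([C@H]2Oc3c(OC)cc(C=O)cc3[C@@H]2CO)cc(OC)c1O | intermediate
20 | malonic acid | OC(=O)CC(=O)O | starting material
21 | 2-{[(2S,3R)-2-(4-hydroxy-3,5-dimethoxyphenyl)-3-(hydroxymethyl)-7-methoxy-2,3-dihydro-1-benzofuran-5-yl]methylidene}propanedioic acid | COc1cc([C@H]2Oc3c(OC)cc(C=C(C(=O)O)C(=O)O)cc3[C@@H]2CO)cc(OC)c1O | intermediate
22 | (2E)-3-[(2S,3R)-2-(4-hydroxy-3,5-dimethoxyphenyl)-3-(hydroxymethyl)-7-methoxy-2,3-dihydro-1-benzofuran-5-yl]prop-2-enoic acid | COc1cc([C@H]2Oc3c(OC)cc(/C=C/C(=O)O)cc3[C@@H]2CO)cc(OC)c1O | target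

## Step count and weak points

Total: 11 steps. Longest linear sequence: 7 steps (steps 5, 6, 7, 8, 9, 10, 11, from 9).

Step 8 (key step). The most likely failure is direct transfer of the syringyl or the alkenyl group from boron to palladium, which would give simple cross-coupling products in place of the metallate shift. The allylic oxygen and the ortho-substituted triflate make this substrate more demanding than simple alkyl-substituted cases. β-Hydride elimination from the C3–palladium intermediate toward the CH2O group, and poor facial selectivity caused by the ortho acetal ether, are the next risks.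
Fallback: an auxiliary-controlled aldol in place of the three-component coupling, setting out from 12 and 2 and rejoining the route at 19.
- Triflate 12 is coupled with BrZnCH2CO2Et (Pd2(dba)3, XPhos, THF) to give ethyl 2-[5-(dimethoxymethyl)-3-methoxy-2-(methoxymethoxy)phenyl]acetate F1.
- LiOH and a buffered work-up give 2-[5-(dimethoxymethyl)-3-methoxy-2-(methoxymethoxy)phenyl]acetic acid F2.
- The pivaloyl mixed anhydride of F2 acylates lithiated (4S)-4-benzyl-1,3-oxazolidin-2-one to give (4S)-4-benzyl-3-{2-[5-(dimethoxymethyl)-3-methoxy-2-(methoxymethoxy)phenyl]acetyl}-1,3-oxazolidin-2-one F3.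
- Bromide 2 is lithiated as in step 8 and quenched with DMF to give 3,5-dimethoxy-4-(methoxymethoxy)benzaldehyde F4.
- The dibutylboron enolate of F3 (Bu2BOTf, iPr2NEt, CH2Cl2, −78 °C) adds to F4 through a chair transition state in an Evans syn-aldol reaction. This should give (4S)-4-benzyl-3-{(2S,3S)-2-[5-(dimethoxymethyl)-3-methoxy-2-(methoxymethoxy)phenyl]-3-[3,5-dimethoxy-4-(methoxymethoxy)phenyl]-3-hydroxypropanoyl}-1,3-oxazolidin-2-one F5, in which the auxiliary fixes the aryl-bearing carbon in the sense of C3.
- LiBH4 removes the auxiliary and gives (1S,2R)-2-[5-(dimethoxymethyl)-3-methoxy-2-(methoxymethoxy)phenyl]-1-[3,5-dimethoxy-4-(methoxymethoxy)phenyl]propane-1,3-diol F6, which has the configuration of 16 without the silyl group.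
- F6 is taken through the conditions of step 10 to 19.

Step 10. The cation at C2 may fragment with loss of the CH2OH carbon to a stilbene, or eliminate reversibly toward C3 and so erode the one centre that cannot be reset. Intermolecular attack of the cation on an electron-rich ring, or of released formaldehyde on the syringyl ring, is a further risk at higher concentration.
Fallback: oxidative ring closure in place of acid ionisation, setting out from 15 and rejoining at 19.
- Protodeboronation of 15 with Bu4NF trihydrate in warm THF/toluene, which also removes the silyl group, gives (2R)-2-[5-(dimethoxymethyl)-3-methoxy-2-(methoxymethoxy)phenyl]-3-[3,5-dimethoxy-4-(methoxymethoxy)phenyl]propan-1-ol F7.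
- Aqueous HCl in THF then frees 4-hydroxy-3-[(2R)-1-hydroxy-3-(4-hydroxy-3,5-dimethoxyphenyl)propan-2-yl]-5-methoxybenzaldehyde F8. No cation can form at this stage, because C2 carries no leaving group.
- Ag2O in CH2Cl2 oxidises the syringyl phenol of F8 to quinone methide 18 under neutral conditions, and 18 closes to 19.

Step 11. At 80 °C in pyridine the phenoxide of the syringyl ring may expel the ring oxygen, which is para to an electron-poor side chain. The resulting quinone methide can lose formaldehyde or add the amine, which would open the ring irreversibly.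
Fallback: olefination without base, setting out from 19 and rejoining at 22.
- Wittig reaction of 19 with allyl (triphenylphosphoranylidene)acetate in toluene gives prop-2-enyl (2E)-3-[(2S,3R)-2-(4-hydroxy-3,5-dimethoxyphenyl)-3-(hydroxymethyl)-7-methoxy-2,3-dihydro-1-benzofuran-5-yl]prop-2-enoate F9.
- Pd(PPh3)4 with morpholine in THF at room temperature removes the allyl group to give 22.

Step 5. Chloromethyl methyl ether is a very reactive electrophile, so etherification of both hydroxyls, or of the less acidic one, may compete once some product has formed.
Fallback: carry the selectivity with a less reactive electrophile, setting out from 9 and rejoining at 11.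
- Benzyl bromide with Li2CO3 in DMF gives 4-(benzyloxy)-3-hydroxy-5-methoxybenzaldehyde F10.
- Triflation as in step 6 gives 2-(benzyloxy)-5-formyl-3-methoxyphenyl trifluoromethanesulfonate F11.
- BCl3 with pentamethylbenzene at −78 °C removes the benzyl group to give 5-formyl-2-hydroxy-3-methoxyphenyl trifluoromethanesulfonate F12.
- With only one hydroxyl left, MOMCl and iPr2NEt convert F12 into 11.

Step 4. Exchange of catechol by the tertiary diol may stay incomplete, and the moisture-sensitive alkenyl catecholboronate may lose boron by hydrolysis during the exchange.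
Fallback: pass through isolable boron compounds, setting out from 6 and rejoining at 8.
- Hydroboration of 6 with pinacolborane and Cp2ZrHCl (cat.) gives 2-[(E)-3-(tert-butyldimethylsilyloxy)prop-1-enyl]-4,4,5,5-tetramethyl-1,3,2-dioxaborolane F13.
- NaIO4 with NH4OAc in aqueous acetone cleaves the pinacol to give (E)-3-(tert-butyldimethylsilyloxy)prop-1-enylboronic acid F14.
- Condensation of F14 with diol 4 over MgSO4 in CH2Cl2 gives 8.

## Further compounds

F1 | step 8 | ethyl 2-[5-(dimethoxymethyl)-3-methoxy-2-(methoxymethoxy)phenyl]acetate | CCOC(=O)Cc1cc(C(OC)OC)cc(OC)c1OCOC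
F2 | step 8 | 2-[5-(dimethoxymethyl)-3-methoxy-2-(methoxymethoxy)phenyl]acetic acid | OC(=O)Cc1cc(C(OC)OC)cc(OC)c1OCOC
F3 | step 8 | (4S)-4-benzyl-3-{2-[5-(dimethoxymethyl)-3-methoxy-2-(methoxymethoxy)phenyl]acetyl}-1,3-oxazolidin-2-one | O=C(Cc1cc(C(OC)OC)cc(OC)c1OCOC)N1[C@@H](Cc2ccccc2)COC1=O
F4 | step 8 | 3,5-dimethoxy-4-(methoxymethoxy)benzaldehyde | COCOc1c(OC)cc(C=O)cc1OC
F5 | step 8 | (4S)-4-benzyl-3-{(2S,3S)-2-[5-(dimethoxymethyl)-3-methoxy-2-(methoxymethoxy)phenyl]-3-[3,5-dimethoxy-4-(methoxymethoxy)phenyl]-3-hydroxypropanoyl}-1,3-oxazolidin-2-one | COCOc1c(OC)cc(C(OC)OC)cc1[C@H](C(=O)N1[C@@H](Cc2ccccc2)COC1=O)[C@H](O)c1cc(OC)c(OCOC)c(OC)c1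
F6 | step 8 | (1S,2R)-2-[5-(dimethoxymethyl)-3-methoxy-2-(methoxymethoxy)phenyl]-1-[3,5-dimethoxy-4-(methoxymethoxy)phenyl]propane-1,3-diol | COCOc1c(OC)cc(C(OC)OC)cc1[C@H](CO)[C@H](O)c1cc(OC)c(OCOC)c(OC)c1
F7 | step 10 | (2R)-2-[5-(dimethoxymethyl)-3-methoxy-2-(methoxymethoxy)phenyl]-3-[3,5-dimethoxy-4-(methoxymethoxy)phenyl]propan-1-ol | COCOc1c(OC)cc(C(OC)OC)cc1[C@H](CO)Cc1cc(OC)c(OCOC)c(OC)c1
F8 | step 10 | 4-hydroxy-3-[(2R)-1-hydroxy-3-(4-hydroxy-3,5-dimethoxyphenyl)propan-2-yl]-5-methoxybenzaldehyde | O=Cc1cc(OC)c(O)c(c1)[C@H](CO)Cc1cc(OC)c(O)c(OC)c1
F9 | step 11 | prop-2-enyl (2E)-3-[(2S,3R)-2-(4-hydroxy-3,5-dimethoxyphenyl)-3-(hydroxymethyl)-7-methoxy-2,3-dihydro-1-benzofuran-5-yl]prop-2-enoate | COc1cc([C@H]2Oc3c(OC)cc(/C=C/C(=O)OCC=C)cc3[C@@H]2CO)cc(OC)c1O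
F10 | step 5 | 4-(benzyloxy)-3-hydroxy-5-methoxybenzaldehyde | COc1cc(C=O)cc(O)c1OCc1ccccc1
F11 | step 5 | 2-(benzyloxy)-5-formyl-3-methoxyphenyl trifluoromethanesulfonate | COc1cc(C=O)cc(OS(=O)(=O)C(F)(F)F)c1OCc1ccccc1
F12 | step 5 | 5-formyl-2-hydroxy-3-methoxyphenyl trifluoromethanesulfonate | COc1cc(C=O)cc(OS(=O)(=O)C(F)(F)F)c1O
F13 | step 4 | 2-[(E)-3-(tert-butyldimethylsilyloxy)prop-1-enyl]-4,4,5,5-tetramethyl-1,3,2-dioxaborolane | CC(C)(C)[Si](C)(C)OC/C=C/B1OC(C)(C)C(C)(C)O1
F14 | step 4 | (E)-3-(tert-butyldimethylsilyloxy)prop-1-enylboronic acid | CC(C)(C)[Si](C)(C)OC/C=C/B(O)O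
A1 | alternative 1 | (2S)-6-bromo-8-methoxy-2-[3,5-dimethoxy-4-(pivaloyloxy)phenyl]chroman-4-one | COc1cc([C@@H]2CC(=O)c3cc(Br)cc(OC)c3O2)cc(OC)c1OC(=O)C(C)(C)C
A2 | alternative 1 | methyl (2S,3S)-5-bromo-2-[3,5-dimethoxy-4-(pivaloyloxy)phenyl]-7-methoxy-2,3-dihydro-1-benzofuran-3-carboxylate | COc1cc([C@H]2Oc3c(OC)cc(Br)cc3[C@@H]2C(=O)OC)cc(OC)c1OC(=O)C(C)(C)C
A3 | alternative 2 | 4-bromo-6-[2-(tert-butyldimethylsilyloxy)ethylidene]-2-methoxycyclohexa-2,4-dien-1-one | O=C1C(OC)=CC(Br)=CC1=CCO[Si](C)(C)C(C)(C)C
A4 | alternative 2 | 4-[(2S,3R)-5-bromo-3-(tert-butyldimethylsilyloxymethyl)-7-methoxy-2,3-dihydro-1-benzofuran-2-yl]-2,6-dimethoxyphenyl pivalate | COc1cc([C@H]2Oc3c(OC)cc(Br)cc3[C@@H]2CO[Si](C)(C)C(C)(C)C)cc(OC)c1OC(=O)C(C)(C)C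
A5 | alternative 3 | methyl (2E)-3-{3-[(2R)-1-(tert-butyldimethylsilyloxy)-3-(4-hydroxy-3,5-dimethoxyphenyl)propan-2-yl]-4-hydroxy-5-methoxyphenyl}prop-2-enoate | COC(=O)/C=C/c1cc(OC)c(O)c(c1)[C@H](CO[Si](C)(C)C(C)(C)C)Cc1cc(OC)c(O)c(OC)c1
A6 | alternative 3 | methyl (2E)-3-[(2S,3R)-3-(tert-butyldimethylsilyloxymethyl)-2-(4-hydroxy-3,5-dimethoxyphenyl)-7-methoxy-2,3-dihydro-1-benzofuran-5-yl]prop-2-enoate | COc1cc([C@H]2Oc3c(OC)cc(/C=C/C(=O)OC)cc3[C@@H]2CO[Si](C)(C)C(C)(C)C)cc(OC)c1O
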